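- The constants are not given, so I read one combination of them from the readings.

| flask | starting material | reagent | free catalyst | time |
|---|---|---|---|---|
| summer | 0.800 M | 0.800 M | 0.0640 M |  |
| dusk | 0.400 M | 0.400 M | 0.0640 M |  |
| autumn | 0.800 M | 0.400 M | 0.0640 M |  |
| noon | 0.800 M | 0.400 M | 0.130 M | 5.2 h |

- summer run (time / h: [target] / M): 0.65: 0.189; 1.3: 0.278; 1.9: 0.315; 2.6: 0.342; 3.2: 0.360; 3.9: 0.373; 4.5: 0.385; 5.2: 0.400
- dusk run (time / h: [target] / M): 0.65: 0.051; 1.3: 0.085; 1.9: 0.099; 2.6: 0.109; 3.2: 0.112; 3.9: 0.120; 4.5: 0.126; 5.2: 0.131
- autumn run (time / h: [target] / M): 0.65: 0.103; 1.3: 0.150; 1.9: 0.178; 2.6: 0.193; 3.2: 0.204; 3.9: 0.211; 4.5: 0.213; 5.2: 0.220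

(scatter of a reading: 0.004 M)

- Overall: starting material + reagent -> target, with free catalyst as catalyst.
- Constant volume, constant temperature.
- "The second partner" is reagent.
- An order is taken over about fifteen percent of the charge, up and down.

- apparent order in [reagent] of the starting rate, round the charge of the summer run (the rate where two percent of its starting material have turned into target)
- apparent order in [starting material] of the starting rate, round the charge of the summer run (the rate where two percent of its starting material have turned into target) (one fixed amount of target, the same in the runs compared)
- target in the noon run at 5.2 h, as a share of the starting material charged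
- which of these the readings show (the substrate pairs with itself / the second partner ties up the catalyst / nothing beyond the main steps / the catalyst dies by itself)

- I call it the dose: the rate constant times the time integral of c(free catalyst), taken from the target by the integrated law of rate proportional to c(free catalyst)·c(starting material)·c(reagent).
- At 5.2 h, the summer, dusk and autumn runs give doses of 1.25 M⁻¹, 1.22 M⁻¹ and 1.19 M⁻¹, with a mean D of 1.22 M⁻¹.
- These doses lie close together across the charges, so I take first order in each partner and a catalyst that dies by itself, with time as the clock.
- First rung: the mean dose at 0.65 h is 0.384 M⁻¹. Taking D as the whole dose for a first estimate and the death as first order, I read a catalyst lifetime of 1.72 h.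
- Second rung: at the starting rate of dose, the summer run reaches half conversion in 1.76 h by my reckoning, about equal to that lifetime, so in the summer run conversion and catalyst death run on one time scale.
- Third rung: 5.2 h is 3.02 lifetimes, and by this reckoning 4.86% of the charged catalyst is still free then, which is the correction to taking D as the whole dose.
- With first-order death, the dose at a fixed time scales with the catalyst charged. The noon run therefore gets 2.48 M⁻¹.
- Its reagent is the limiting reagent, with a ceiling of 50.0%, and the integrated law gives me 38.6%.
- The forecast says 32%, with orders 1 in reagent and 1 in starting material, and the catalyst dies by itself. It reads the tail as one that “suggests death second order in catalyst”, so my figure stands higher than its figure.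

The equations behind the runs:

    free catalyst + starting material + reagent → target + free catalyst (10.91 M⁻² h⁻¹)
    free catalyst → spent catalyst (0.5544 h⁻¹)

- The noon run gives 38.2%, the orders round the summer charge are 1.0 in reagent and 1.0 in starting material, and the answer is that the catalyst dies by itself. The fit with nothing beyond the main steps forecast 42.8% for this flask. Read backwards, 38.2% is a dose of 2.41 M⁻¹, which is 1.98 times D for 2.03 times the catalyst. The summer reading of 0.400 M at 5.2 h carries a scatter of 0.004 M; half conversion in the summer run needs a dose of 1.25 M⁻¹, just above D, and that point comes at 8.87 h.

The readings come from a simulation from invented constants.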